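## Analysis of the target

Agehoustin B (17) is a flavone: a 4H-chromen-4-one (benzo ring A fused to pyranone ring C) carrying an aryl ring B at C2. Ring A has methoxy groups at C5, C6 and C7 and a hydrogen at C8. Ring B has methoxy groups at C2', C3', C4' and C5' and a hydrogen at C6'. The molecule has no stereocentre and no stereogenic double bond, so stereochemistry appears only in transient racemic intermediates and has no bearing on the product. The sensitive sites are the seven aryl methyl ethers and the two electron-rich arenes, which are open to electrophilic halogenation and oxidation. Among the ethers, the C5 methoxy group peri to the C4 carbonyl is the one most easily cleaved by Lewis acids or hydrogen halides. The difficulty is not the skeleton but the regiochemistry of oxygenation of ring B: four adjacent C–O bonds, with the two remaining carbons differentiated as C1' (bonded to C2) and C6' (bonded to H). Ring A, by contrast, is contained complete in a purchasable 2'-hydroxyacetophenone. The strategy rests on the observation that C2', C3', C4' and C5', each bonded to oxygen, map onto the four ring carbons of a squarate ester. Only C1' and C6' then have to be added, as the two carbons of a 1,1-disubstituted alkene whose substituent is the future C2 at the aldehyde oxidation level.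

## Retrosynthetic reasoning

Ring C. Target 17 is opened at O1–C2 and the C2=C3 unsaturation is removed, which leads back to the 2'-hydroxychalcone 15. This cut is preferred to a C2–C1' aryl coupling, which would need a chromone with a leaving group at C2 and a tetraoxygenated aryl metal. Forward, the phenol oxygen must add to the enone β-carbon and the resulting ring must be dehydrogenated across C2–C3 without touching seven methyl ethers.

Enone. Chalcone 15 is cut at the enone double bond (the future C2–C3) into aldehyde 12 and acetophenone 13. What is gained is that ring A with all three methoxy groups arrives intact in commercial 13, so the whole problem is reduced to aldehyde 12. Forward, a crossed aldol condensation is needed, and it can run in one direction only because 12 cannot enolise.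

Functional group adjustment. Aldehyde 12 is traced to its diethyl acetal 11, and 11 to the hydroquinone 10 by removing the methyl groups from O2' and O5'. The acetal is there because the aldehyde carbon has to pass through an organolithium step and a thermolysis. The two free hydroxyls are exactly what the ring expansion leaves behind. Forward, two O-methylations and an acetal hydrolysis are required.

Ring B, the key disconnection. Hydroquinone 10 is cut at C5'–C6' and contracted, through cyclohexadienone 9 and dienylketene 8, to the 4-alkenyl-4-hydroxycyclobutenone 7. The cut is made here because it turns the four contiguous oxygen-bearing carbons into one four-carbon unit that already carries all four oxygens. Building the same pattern on a preformed benzene would take several regiocontrolled C–O bond formations. Forward, a conrotatory ring opening, a six-electron ring closure and an enolisation must follow one another, and the alkenyl group must turn toward the ketene.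

Cyclobutenone. Compound 7 is cut at C1'–C2', the bond between the alkene α-carbon and the carbinol carbon, into dimethyl squarate 4 and the vinyllithium 5. Because 4 is symmetric, the two carbonyl groups are equivalent and no regiochemical question arises. The forward addition only has to stop after one equivalent.

Vinyl unit. Vinyllithium 5 comes from vinyl bromide 3 by halogen–lithium exchange, and 3 from acrolein diethyl acetal 1 through the dibromide 2 by bromination and single dehydrobromination. The forward elimination must remove the C2 hydrogen, which the neighbouring acetal acidifies.

## Alternatives that were turned down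

Alternative 1: Ring A would be built last on a preformed 4-pyranone that already carries ring B.
- Disconnection and key step: photolysis of diazoketone A1 would trigger a Wolff rearrangement to a ketene whose vinyl partner is the pyranone C2=C3 bond. Cycloaddition with the symmetric ynediether A2 would form C5–C6 and C7–C8. Four-electron opening of the resulting cyclobutenone and six-electron closure through C4a–C5 would then give flavone A3.
- For: three C–C bonds and a ring are made in one operation, against one bond in the chosen key step. The symmetric alkyne removes any regiochemical issue, and the C5 hydroxyl emerges differentiated. On bonds formed per step this alternative is stronger.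
- Against: the ring it builds is the one that can be bought complete in 13. The 2,3,4,5-tetramethoxyphenyl group must still be obtained elsewhere to make A1, so the scarce fragment is not addressed. A2 is a labile reagent that needs its own multistep preparation, and A1 requires a pyranone carboxylic acid and diazo chemistry. After the annulation, two tert-butyl ethers of A3 must be cleaved and three phenols, one of them chelated to the carbonyl, methylated.
- Comparison: the chosen strategy gives up bond count in the key step, but it builds the ring that is hard to buy from a commodity four-carbon unit and leaves ring A untouched.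

Alternative 2: Ring B would be built on the intact chromone by a carbene benzannulation.
- Disconnection and key step: the alkenyl(methoxy)carbene complex A4 and the terminal alkyne A5 would combine with insertion of one CO ligand to form C5'–C6', C1'–C2' and C2'–C3'. This gives the 2'-phenol A6, and one O-methylation would finish the synthesis.
- For: this is the most convergent option. It forms three bonds in the key step and needs neither the chalcone nor an oxidation, and the terminal alkyne fixes the regiochemistry. On convergence and step count after the key step it is stronger than the chosen route.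
- Against: A4 is not a routine carbene complex. Its dioxygenated vinyl group requires a stereodefined 1,2-dimethoxyvinyl anion and stoichiometric zerovalent chromium. A5 is an electron-poor conjugated alkyne and a Michael acceptor, the class for which CO insertion competes least well with cyclopentannulation and furan formation. Oxidative removal of the Cr(CO)3 fragment from the p-methoxyphenol A6 risks oxidation to the quinone level, and A5 itself needs several steps from 13.
- Comparison: the chosen strategy reaches the same four oxygenated carbons by metal-free thermal pericyclic chemistry on a symmetric building block, with no regiochemical or chemoselectivity question in the ring-forming step. The price is a linear but routine end game.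

Alternative 3: Ring A would be folded from a pyranone-masked polyketide chain.
- Disconnection and key step: an alkoxide base would convert the α-methoxy β-keto ester A7 into an extended enolate. Attack of this enolate through C4a on the ester carbon would form C4a–C5, and loss of the alkoxide and enolisation would give the 5,7-dihydroxyflavone A8. Two O-methylations would follow.
- For: the chemistry is purely ionic and mild, with no thermolysis, photolysis or metal. The oxygenation pattern of ring A is written into the chain. On mildness of the key step it is stronger than the chosen route.
- Against: it again builds the purchasable ring A and must import ring B. A7 needs a 2-methyl-6-aryl-4-pyranone, lateral deprotonation and acylation with a methoxymalonyl unit, which is a long preparation. A7 also offers the base several other outlets: retro-Claisen cleavage, conjugate opening of the pyranone, and closure through oxygen instead of through C4a, the least nucleophilic carbon of the extended enolate.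
- Comparison: the chosen strategy is shorter and puts its single demanding step on the fragment that actually needs constructing.

Key step: step 4

Assumption: 1, 4 and 13 are taken as purchasable and used as bought; because 17 is achiral, the racemic nature of 2, 7, 14 and 16 raises no stereochemical question.

## Route

Step 1
Reactants: 1 acrolein diethyl acetal (3,3-diethoxyprop-1-ene)
Product: 2 2,3-dibromo-1,1-diethoxypropane (racemic)
Conditions: Br2 (1.0 equiv), CH2Cl2, −20 °C
Reagents that add atoms: bromine, BrBr
Why: Electrophilic anti addition of bromine to an isolated terminal alkene; the acetal is inert while the mixture is kept cold and acid-free, and the single new stereocentre is racemic and is removed in step 2.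

Step 2
Reactants: 2 2,3-dibromo-1,1-diethoxypropane
Product: 3 2-bromo-3,3-diethoxyprop-1-ene
Conditions: KOt-Bu (1.05 equiv), THF, 0 °C
Reagents that add atoms: none
Why: E2 dehydrobromination; the C2 hydrogen is the more acidic one because it is flanked by bromine and by the acetal carbon with its two oxygens, and the primary C3 bromide is the leaving group, so the 1,1-disubstituted vinyl bromide should result. One equivalent of base at 0 °C should avoid the slower second elimination.

Step 3
Reactants: 3 2-bromo-3,3-diethoxyprop-1-ene; 4 dimethyl squarate (3,4-dimethoxycyclobut-3-ene-1,2-dione)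
Product: 7 4-(3,3-diethoxyprop-1-en-2-yl)-4-hydroxy-2,3-dimethoxycyclobut-2-en-1-one (racemic), via vinyllithium 5 (not isolated), via lithium alkoxide 6 (not isolated)
Conditions: 3, t-BuLi (2.0 equiv), THF, −78 °C; cannulated into 4, THF, −78 °C; sat. aq. NH4Cl, −78 °C
Reagents that add atoms: none
Why: Bromine–lithium exchange at an sp2 carbon gives 5, and 1,2-addition to one of the two equivalent carbonyl groups of symmetric 4 gives 6; the remaining carbonyl of 6 is a deactivated vinylogous ester, so inverse addition at low temperature should stop at mono-addition. The new carbinol stereocentre is racemic and is erased in step 4.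

Step 4
Reactants: 7 4-(3,3-diethoxyprop-1-en-2-yl)-4-hydroxy-2,3-dimethoxycyclobut-2-en-1-one
Product: 10 5-(diethoxymethyl)-2,3-dimethoxybenzene-1,4-diol, via dienylketene 8 (not isolated), via cyclohexadienone 9 (not isolated)
Conditions: degassed p-xylene (0.02 M), 138 °C, Ar, base-washed glassware
Reagents that add atoms: none
Why: This is a Moore rearrangement, the known thermal ring expansion of squarate-derived 4-alkenyl-4-hydroxycyclobutenones to hydroquinones. Heating should cause four-electron conrotatory opening of the C1–C4 bond of 7 to dienylketene 8, in which the former squarate carbons form the ketene–enol chain and the 1,1-disubstituted alkene sits at its end. Ring B then closes as a six-membered carbocycle by a thermally allowed six-electron disrotatory electrocyclisation in which the ketene carbon bonds to the terminal CH2, forming C5'–C6' and giving cyclohexadienone 9. A single keto–enol proton shift from the ring CH2 aromatises 9 to hydroquinone 10. No stereocentre is created, and the one stereocentre of racemic 7 disappears on ring opening. The selectivity needed is torquoselectivity: the alkenyl group must rotate inward, cis to the ketene, and this is secured by the C4 hydroxyl, a lone-pair donor that prefers outward rotation; inward rotation of the hydroxyl would instead let it trap the ketene by lactonisation. The substitution pattern is not in question, because 4 is symmetric and the alkene has one free terminus, so the acetal carbon must end on C1' between C2'–O and C6'–H. Exclusion of oxygen should keep 10 at the hydroquinone oxidation level, and it is carried crude into step 5.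

Step 5
Reactants: 10 5-(diethoxymethyl)-2,3-dimethoxybenzene-1,4-diol
Product: 11 1-(diethoxymethyl)-2,3,4,5-tetramethoxybenzene
Conditions: MeI (excess), K2CO3, degassed DMF, 25 °C, Ar
Reagents that add atoms: iodomethane, CI
Why: Williamson O-methylation of both phenols; the acetal is stable to base, and exclusion of air keeps the electron-rich hydroquinone anion from being oxidised.

Step 6
Reactants: 11 1-(diethoxymethyl)-2,3,4,5-tetramethoxybenzene
Product: 12 2,3,4,5-tetramethoxybenzaldehyde
Conditions: 1 M aq. HCl, THF, 25 °C
Reagents that add atoms: water, O
Why: Acid-catalysed acetal hydrolysis, fast for an electron-rich benzylic acetal; aryl methyl ethers are untouched by dilute acid at room temperature.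

Step 7
Reactants: 12 2,3,4,5-tetramethoxybenzaldehyde; 13 2'-hydroxy-4',5',6'-trimethoxyacetophenone [1-(2-hydroxy-4,5,6-trimethoxyphenyl)ethan-1-one]
Product: 15 (E)-1-(2-hydroxy-4,5,6-trimethoxyphenyl)-3-(2,3,4,5-tetramethoxyphenyl)prop-2-en-1-one, via aldol adduct 14 (not isolated)
Conditions: KOH, EtOH–H2O, 25 °C
Reagents that add atoms: none
Why: Claisen–Schmidt condensation; 12 cannot enolise, so only the methyl ketone of 13 acts as nucleophile, and E1cB dehydration of 14 should give the conjugated E enone. Any 15 that closes to flavanone 16 under the basic conditions is carried forward, since step 8 oxidises both.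

Step 8
Reactants: 15 (E)-1-(2-hydroxy-4,5,6-trimethoxyphenyl)-3-(2,3,4,5-tetramethoxyphenyl)prop-2-en-1-one
Product: 17 Agehoustin B [5,6,7-trimethoxy-2-(2,3,4,5-tetramethoxyphenyl)-4H-chromen-4-one], via flavanone 16 (not isolated)
Conditions: I2 (10 mol %), DMSO, 130 °C
Reagents that add atoms: none
Why: Iodine-catalysed oxidative cyclisation of a 2'-hydroxychalcone: intramolecular oxa-Michael addition closes ring C to 16, and iodination at C3 followed by loss of HI introduces the C2=C3 bond. DMSO reoxidises HI to I2, so free HI stays low and the methyl ethers should survive.

## Compound list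

1 | acrolein diethyl acetal (3,3-diethoxyprop-1-ene) | C=CC(OCC)OCC | starting material
2 | 2,3-dibromo-1,1-diethoxypropane (racemic) | CCOC(OCC)C(Br)CBr | intermediate
3 | 2-bromo-3,3-diethoxyprop-1-ene | CCOC(OCC)C(Br)=C | intermediate
4 | dimethyl squarate (3,4-dimethoxycyclobut-3-ene-1,2-dione) | COC1=C(OC)C(=O)C1=O | starting material
5 | (3,3-diethoxyprop-1-en-2-yl)lithium | [Li]C(=C)C(OCC)OCC | intermediate
6 | lithium 1-(3,3-diethoxyprop-1-en-2-yl)-2,3-dimethoxy-4-oxocyclobut-2-en-1-olate (racemic) | [Li]OC1(C(=C)C(OCC)OCC)C(OC)=C(OC)C1=O | intermediate
7 | 4-(3,3-diethoxyprop-1-en-2-yl)-4-hydroxy-2,3-dimethoxycyclobut-2-en-1-one (racemic) | CCOC(OCC)C(=C)C1(O)C(OC)=C(OC)C1=O | intermediate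
8 | (3Z)-5-(diethoxymethyl)-4-hydroxy-2,3-dimethoxyhexa-1,3,5-trien-1-one (alkenyl group cis to the ketene carbon) | O=C=C(OC)/C(OC)=C(/O)C(=C)C(OCC)OCC | intermediate
9 | 5-(diethoxymethyl)-4-hydroxy-2,3-dimethoxycyclohexa-2,4-dien-1-one | CCOC(OCC)C1=C(O)C(OC)=C(OC)C(=O)C1 | intermediate
10 | 5-(diethoxymethyl)-2,3-dimethoxybenzene-1,4-diol | CCOC(OCC)c1cc(O)c(OC)c(OC)c1O | intermediate
11 | 1-(diethoxymethyl)-2,3,4,5-tetramethoxybenzene | CCOC(OCC)c1cc(OC)c(OC)c(OC)c1OC | intermediate
12 | 2,3,4,5-tetramethoxybenzaldehyde | COc1cc(C=O)c(OC)c(OC)c1OC | intermediate
13 | 2'-hydroxy-4',5',6'-trimethoxyacetophenone | CC(=O)c1c(O)cc(OC)c(OC)c1OC | starting material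
14 | 3-hydroxy-1-(2-hydroxy-4,5,6-trimethoxyphenyl)-3-(2,3,4,5-tetramethoxyphenyl)propan-1-one (racemic) | COc1cc(C(O)CC(=O)c2c(O)cc(OC)c(OC)c2OC)c(OC)c(OC)c1OC | intermediate
15 | (E)-1-(2-hydroxy-4,5,6-trimethoxyphenyl)-3-(2,3,4,5-tetramethoxyphenyl)prop-2-en-1-one | COc1cc(/C=C/C(=O)c2c(O)cc(OC)c(OC)c2OC)c(OC)c(OC)c1OC | intermediate
16 | 5,6,7-trimethoxy-2-(2,3,4,5-tetramethoxyphenyl)chroman-4-one (racemic) | COc1cc(C2CC(=O)c3c(OC)c(OC)c(OC)cc3O2)c(OC)c(OC)c1OC | intermediate
17 | Agehoustin B, 5,6,7-trimethoxy-2-(2,3,4,5-tetramethoxyphenyl)-4H-chromen-4-one | COc1cc(-c2cc(=O)c3c(OC)c(OC)c(OC)cc3o2)c(OC)c(OC)c1OC | target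

## Step count and points of risk

Total step count: 8. Longest linear sequence: 8 steps (1 to 17); acetophenone 13 enters unchanged at step 7.

Step 4 (key step). The pericyclic sequence itself is the best-founded part. What is most likely to go wrong is thermal loss of ethanol from the diethyl acetal, assisted by the neighbouring C2' phenol, followed by oligomerisation through a quinone-methide-type species. Oxidation of the hydroquinone by traces of air is the second concern. Fallback, from alkoxide 6 back to 11: quench 6 at −78 °C with MeOTf in place of NH4Cl to give 4-(3,3-diethoxyprop-1-en-2-yl)-2,3,4-trimethoxycyclobut-2-en-1-one F1. The methoxy group is also a donor that rotates outward, so thermolysis of F1 in p-xylene should give 5-(diethoxymethyl)-2,3,4-trimethoxyphenol F2. F2 has no phenol next to the acetal and cannot be oxidised to a quinone without demethylation. Methylation of its single phenol under the conditions of step 5 returns 11.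

Step 3. The vinyllithium carries an ethoxy group β to lithium, so β-elimination of lithium ethoxide can set in if the temperature rises. Over-addition to the product, or addition at the vinylogous ester carbon, can follow from local excess of reagent. Fallback, from 4 back to 12: use the unfunctionalised isopropenyllithium F4, made from 2-bromopropene F3 and t-BuLi. Addition to 4 should give 4-hydroxy-2,3-dimethoxy-4-(prop-1-en-2-yl)cyclobut-2-en-1-one F5, and thermolysis as in step 4 should give 2,3-dimethoxy-5-methylbenzene-1,4-diol F6. Methylation as in step 5 gives 1,2,3,4-tetramethoxy-5-methylbenzene F7. Oxidation of its methyl group, activated by ortho and para methoxy groups, with DDQ in wet dioxane should give aldehyde 12. This last oxidation is the weak point of the fallback, because over-oxidation of the ring is possible.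

Step 5. Under basic conditions the hydroquinone anion is oxidised very easily by adventitious oxygen, and the phenoxide next to the acetal can expel ethoxide. Fallback, from 10 back to 12: hydrolyse the acetal first (dilute aq. HCl, THF, Ar) to 2,5-dihydroxy-3,4-dimethoxybenzaldehyde F8. The formyl group makes the ring less electron-rich, and its hydrogen bond to the C2' hydroxyl tempers that phenol. Methylation of F8 with MeI and K2CO3 in DMF at 50 °C then gives 12 directly, bypassing 11.

Step 2. Removal of a C3 hydrogen instead of the C2 hydrogen would give the regioisomeric vinyl bromide, and a second elimination would lead to the alkyne level. Fallback, replacing 1 by acrolein F9 and rejoining at 3: brominate F9 to 2,3-dibromopropanal F10 and eliminate with Et3N to 2-bromoacrolein F11. Here the aldehyde makes the C2 hydrogen the only acidic one, so the regiochemistry is unambiguous. Acetalisation of F11 with HC(OEt)3 in EtOH with catalytic NH4NO3 gives 3.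

Step 8. Hydrogen iodide that is not reoxidised fast enough can cleave the peri C5 methyl ether, and iodine can substitute the electron-rich C8 position. Fallback, from 12 back to 17, closing ring C by dehydration instead of oxidation: oxidise 12 with NaClO2, NaH2PO4 and 2-methylbut-2-ene to 2,3,4,5-tetramethoxybenzoic acid F12, and convert it with (COCl)2 and catalytic DMF into 2,3,4,5-tetramethoxybenzoyl chloride F13. C-acylation of the dianion of 13 (LiN(SiMe3)2, 3 equiv, THF, −78 °C) with F13 should give 1-(2-hydroxy-4,5,6-trimethoxyphenyl)-3-(2,3,4,5-tetramethoxyphenyl)propane-1,3-dione F14. Cyclodehydration of F14 in AcOH with catalytic H2SO4 at 90 °C gives 17.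

## Further compounds

F1 | step 4 | 4-(3,3-diethoxyprop-1-en-2-yl)-2,3,4-trimethoxycyclobut-2-en-1-one (racemic) | CCOC(OCC)C(=C)C1(OC)C(OC)=C(OC)C1=O
F2 | step 4 | 5-(diethoxymethyl)-2,3,4-trimethoxyphenol | CCOC(OCC)c1cc(O)c(OC)c(OC)c1OC
F3 | step 3 | 2-bromopropene | CC(Br)=C
F4 | step 3 | isopropenyllithium (prop-1-en-2-yllithium) | [Li]C(C)=C
F5 | step 3 | 4-hydroxy-2,3-dimethoxy-4-(prop-1-en-2-yl)cyclobut-2-en-1-one (racemic) | CC(=C)C1(O)C(OC)=C(OC)C1=O
F6 | step 3 | 2,3-dimethoxy-5-methylbenzene-1,4-diol | Cc1cc(O)c(OC)c(OC)c1O
F7 | step 3 | 1,2,3,4-tetramethoxy-5-methylbenzene | Cc1cc(OC)c(OC)c(OC)c1OC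
F8 | step 5 | 2,5-dihydroxy-3,4-dimethoxybenzaldehyde | O=Cc1cc(O)c(OC)c(OC)c1O
F9 | step 2 | acrolein (prop-2-enal) | C=CC=O
F10 | step 2 | 2,3-dibromopropanal (racemic) | O=CC(Br)CBr
F11 | step 2 | 2-bromoacrolein (2-bromoprop-2-enal) | C=C(Br)C=O
F12 | step 8 | 2,3,4,5-tetramethoxybenzoic acid | COc1cc(C(=O)O)c(OC)c(OC)c1OC
F13 | step 8 | 2,3,4,5-tetramethoxybenzoyl chloride | COc1cc(C(=O)Cl)c(OC)c(OC)c1OC
F14 | step 8 | 1-(2-hydroxy-4,5,6-trimethoxyphenyl)-3-(2,3,4,5-tetramethoxyphenyl)propane-1,3-dione | COc1cc(C(=O)CC(=O)c2c(O)cc(OC)c(OC)c2OC)c(OC)c(OC)c1OC
A1 | alternative 1 | 2-(2-diazoacetyl)-6-(2,3,4,5-tetramethoxyphenyl)-4H-pyran-4-one | COc1cc(-c2cc(=O)cc(C(=O)C=[N+]=[N-])o2)c(OC)c(OC)c1OC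
A2 | alternative 1 | di-tert-butoxyethyne | CC(C)(C)OC#COC(C)(C)C
A3 | alternative 1 | 6,7-di-tert-butoxy-5-hydroxy-2-(2,3,4,5-tetramethoxyphenyl)chromen-4-one | COc1cc(-c2cc(=O)c3c(O)c(OC(C)(C)C)c(OC(C)(C)C)cc3o2)c(OC)c(OC)c1OC
A4 | alternative 2 | pentacarbonyl[(Z)-1,2-dimethoxyethenyl(methoxy)carbene]chromium, (CO)5Cr=C(OMe)C(OMe)=CH(OMe) | CO/C=C(\OC)C(OC)=[Cr](=C=O)(=C=O)(=C=O)(=C=O)=C=O
A5 | alternative 2 | 2-ethynyl-5,6,7-trimethoxy-4H-chromen-4-one | C#Cc1cc(=O)c2c(OC)c(OC)c(OC)cc2o1
A6 | alternative 2 | 2-(2-hydroxy-3,4,5-trimethoxyphenyl)-5,6,7-trimethoxychromen-4-one | COc1cc(-c2cc(=O)c3c(OC)c(OC)c(OC)cc3o2)c(O)c(OC)c1OC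
A7 | alternative 3 | methyl 2-methoxy-3-oxo-4-[4-oxo-6-(2,3,4,5-tetramethoxyphenyl)-4H-pyran-2-yl]butanoate (racemic) | COC(=O)C(OC)C(=O)Cc1cc(=O)cc(-c2cc(OC)c(OC)c(OC)c2OC)o1
A8 | alternative 3 | 5,7-dihydroxy-6-methoxy-2-(2,3,4,5-tetramethoxyphenyl)chromen-4-one | COc1cc(-c2cc(=O)c3c(O)c(OC)c(O)cc3o2)c(OC)c(OC)c1OC
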